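A one-step picture, substrate and coupling partner to target, fails at first look. In the eta run target stands flat near 23.4% from 10.0 h to 20.0 h, yet isomer of the product climbs from 7.8% to 17.4%. So target leaks into isomer of the product.

common to all: catalyst 1.3 mM
- eta: substrate 0.38 M; coupling partner 0.19 M; the very flask that is asked about, followed so far
- alpha: substrate 0.57 M; coupling partner 0.19 M; run made earlier
- flask: substrate 0.38 M; coupling partner 0.190 M; time 3.0 d

eta run (percent of the substrate charged)

| time / h | target / % | isomer of the product / % |
|---|---|---|
| 3.00 | 12.7 | 1.1 |
| 6.00 | 17.1 | 3.3 |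
| 10.0 | 24.1 | 7.8 |
| 12.0 | 22.7 | 8.9 |
| 15.0 | 24.2 | 11.0 |
| 20.0 | 22.8 | 17.4 |

alpha run (percent of the substrate charged)

| time / d | target / % | isomer of the product / % |
|---|---|---|
| 0.167 | 12.9 | 0.5 |
| 0.500 | 18.5 | 7.6 |
| 0.833 | 16.5 | 12.4 |
| 1.25 | 15.6 | 18.7 |
| 1.67 | 9.8 | 22.6 |
| 2.50 | 3.6 | 26.9 |
| 3.00 | 5.1 | 31.3 |

(readings scatter by 1 percentage point)

* share of target in target plus isomer of the product at 30 min
* share of target in target plus isomer of the product at 3.0 d
* which of target and isomer of the product there is more of at 3.0 d

- a reading or a percentage of target counts all its forms, free or not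

The flask asked about is the eta run carried further. Flat target, with catalyst assumed unchanged, freezes the leak into one pseudo-first-order number: the leak constant 0.983 d⁻¹, the isomer gained per unit time for each unit of target standing. The feed needs a constant too. In the eta run the coupling partner, charged at half the substrate, is the limiting reagent. Its use by 20.0 h gives a first-order loss of c(coupling partner) of 1.96 d⁻¹, with c(substrate) frozen at its mean over that time. A chain of two first-order steps then puts the share of target at 3.0 d at 10.0%.

An objection comes from the alpha run. Its feed, scaled with substrate, is 2.93 d⁻¹, so the same chain gives 7.87%. The alpha run reads 14.0% at 3.00 d. The chain falls short, so a floor of 6.14% is added. It is rough, since it rests on one reading of target, 5.1%, with a scatter of 1 percentage point. With that floor this reckoning commits to a share of 16.1% at 3.0 d, with isomer of the product ahead.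

The forecast gives 98.8% at 30 min, 10% at 3.0 d, and isomer of the product ahead. “Alpha's late readings (share 12–14%) hint at a small equilibrium floor, so I take about 10%.” Its late share stands lower than the one reckoned here.

The flask gives 97.8% at 30 min and 15.9% at 3.0 d, with 7.74% target against 41.0% isomer of the product.

    substrate + coupling partner ⇌ target (K = 67.0 M⁻¹, k = 0.286 M⁻¹ h⁻¹)
    substrate + coupling partner ⇌ isomer of the product (K = 1090 M⁻¹, k = 0.00359 M⁻¹ h⁻¹)
    target + catalyst ⇌ isomer of the product + catalyst, rate k3*[catalyst]*[target] forward; the back reaction follows from the equilibrium constant (k = 30.9 M⁻¹ h⁻¹)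
    catalyst + target ⇌ idle complex (K = 0.845 M⁻¹, k = 5.36 M⁻¹ h⁻¹)

The scheme writes the leak as proportional to catalyst. A neighbouring flask holds 0.0033 M of catalyst in place of 1.3 mM, with its other charges and its time as in the flask. The leak constant 0.983 d⁻¹, scaled with the catalyst charge, becomes 2.49 d⁻¹, and the feed stays 1.96 d⁻¹. The chain then gives 0.826%, and the floor of 6.14% brings the reckoned share to 6.97%. At 3.0 d that neighbouring flask holds 3.42% target and 45.8% isomer of the product, a share of 6.95%.

Readings and results are calculated on assumed constants.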